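**Plan**

- Numbering: C1 = quaternary carbinol bearing C7H2OBz, C2 and C3 = acetoxy carbons, C4=C5 = alkene, C6 = secondary carbinol. The retrosynthesis first cuts the C6–O bond (the C1 oxygen is re-bridged to C4, alkene back at C5=C6), then the two ring bonds C1–C2 and C3–C4.
- Enabling feature: the array C7–C1(O)–C6–C5–C4 is a 2-substituted furan ring whose ring oxygen is the later C1 hydroxyl, and the cis C2/C3 dioxygen pair is a cis-enediol, available as the five-membered ring of vinylene carbonate.
- Forward order: furfuryl alcohol is benzoylated; one intermolecular [4+2] cycloaddition forms C1–C2 and C3–C4 and with them the only carbocycle, as a 7-oxanorbornene; the carbonate is exchanged for two acetates; the oxygen bridge is opened at C4–O by 4-methoxybenzyl alcohol under rhodium catalysis; the benzyl ether is removed.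
- Stereochemistry: the suprafacial endo cycloaddition fixes C1, C2 and C3 relative to one another (C2–O and C3–O cis, both anti to the bridge oxygen). Anti SN2′ attack in the bridge opening sets C6 trans to the C1 oxygen. The absolute configuration is chosen in that same step, where a chiral rhodium catalyst turns only one antipode of the racemic adduct into the C6 ether.

Key step: step 2

Remark: the cycloadduct, the diol and the diacetate made from it are racemates; names, descriptors and SMILES show the antipode that is carried on to the target.
Remark: which hand of the ferrocenyl diphosphine opens the drawn antipode at C4–O is inferred by analogy; if the induction proves opposite, the mirror-image ligand is used in step 5.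

**Step 1**
Reactants: 1 furfuryl alcohol (furan-2-ylmethanol); 2 benzoyl chloride
Product: 3 furfuryl benzoate (furan-2-ylmethyl benzoate)
Conditions: BzCl (1.1 equiv), Et3N (1.3 equiv), DMAP (5 mol%), CH2Cl2, 0 °C to rt
Reagents that add atoms: none
Why: DMAP-catalysed O-acylation of a primary alcohol by an acid chloride under amine base (Schotten–Baumann-type esterification) is fast at 0 °C, the basic medium spares the acid-sensitive furfuryl system, and no stereocentre is formed.

**Step 2**
Reactants: 3 furfuryl benzoate; 4 vinylene carbonate (1,3-dioxol-2-one)
Product: 5 rac-[(1S,2R,3R,4S)-2,3-(carbonyldioxy)-7-oxabicyclo[2.2.1]hept-5-en-1-yl]methyl benzoate (endo cycloadduct: cyclic carbonate on C2/C3 anti to the oxygen bridge, CH2OBz on bridgehead C1)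
Conditions: 4 (3 equiv), BHT (1 mol%), neat, sealed tube, 120–125 °C, 48 h; endo adduct separated from the exo isomer by chromatography and crystallisation
Reagents that add atoms: none
Why: Thermal Diels–Alder reaction: the furan ring of 3 (4π) and the ring-locked cis-enediol carbonate 4 (2π) combine in a concerted, suprafacial–suprafacial [4+2] cycloaddition, the closest known case being the sealed-tube cycloaddition of furan itself with vinylene carbonate. The carbocyclic six-membered ring C1–C6 closes by this intermolecular [4+2] annulation, C1–C2 and C3–C4 forming together, and the former furan oxygen is left as the C1–O–C4 bridge of a 7-oxanorbornene. C1 and C4 are tied cis by that bridge, C2 and C3 are cis because the dienophile geometry is fixed in its ring, and the endo transition state (carbonate tucked under the diene, secondary overlap of its oxygen lone pairs with C5/C6) places C2–O and C3–O anti to the bridge oxygen, which is the C1–O/C2–O trans relation of the target; nothing controls the absolute sense, so 5 is racemic. The selectivity the step needs is endo over exo; for furans it is modest and the addition is reversible, so the temperature is kept at the lowest workable value to stay under kinetic control and the endo adduct is secured by separation from the exo isomer. No regiochemical question arises because 4 is symmetric, and the bridgehead CH2OBz group is only a spectator.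

**Step 3**
Reactants: 5 endo cycloadduct carbonate
Product: 6 rac-[(1S,2R,3S,4S)-2,3-dihydroxy-7-oxabicyclo[2.2.1]hept-5-en-1-yl]methyl benzoate (2-endo,3-endo-diol)
Conditions: K2CO3 (1.5 equiv), THF/H2O (2:1), 0 °C to rt; aq NH4Cl quench
Reagents that add atoms: none
Why: Chemoselective carbonate saponification: hydroxide attacks the carbonyl of the strained, cis-fused five-membered cyclic carbonate far faster than the aryl ester, CO2 leaves as hydrogencarbonate, and because only acyl–oxygen bonds break the C2–O and C3–O bonds keep their endo configuration.

**Step 4**
Reactants: 6 endo,cis-diol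
Product: 7 rac-[(1S,2R,3R,4S)-2,3-diacetoxy-7-oxabicyclo[2.2.1]hept-5-en-1-yl]methyl benzoate (2-endo,3-endo-diacetate)
Conditions: Ac2O (3 equiv), pyridine (4 equiv), DMAP (10 mol%), CH2Cl2, 0 °C to rt
Reagents that add atoms: acetic anhydride, CC(=O)OC(C)=O
Why: DMAP-catalysed acetylation of two secondary hydroxyls is routine, and since no bond to a stereocentre is broken the endo,cis arrangement is carried over unchanged.

**Step 5**
Reactants: 7 endo-diacetate; 8 4-methoxybenzyl alcohol
Product: 9 [(1R,2R,3R,6S)-2,3-diacetoxy-1-hydroxy-6-[(4-methoxybenzyl)oxy]cyclohex-4-en-1-yl]methyl benzoate (C6 ether trans to the C1 hydroxyl and cis to C7; single enantiomer)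
Conditions: [Rh(cod)2]OTf (5 mol%), (S)-1-[(Rp)-2-(diphenylphosphino)ferrocenyl]ethyldi-tert-butylphosphine (Josiphos-type, 6 mol%), 8 (5 equiv), THF, 60 °C; chromatographic separation from the regioisomeric ether
Reagents that add atoms: none
Why: Proposed new method: a cationic monovalent rhodium–diphosphine complex is expected to bind the strained C5=C6 alkene of 7 on the exo face and insert, with retention, into the allylic C4–O bridge bond (remote from the inductively deactivated, quaternary C1), and the alcohol 8 then attacks the resulting rhodium allyl at C6 anti to the metal (SN2′), so that the bridge oxygen stays as the C1 hydroxyl, C6–O is set trans to it and the alkene ends at C4=C5, while the chiral ligand directs the mirror-image antipode to cleavage of its C1–O bond and thus to a separable constitutional isomer (parallel kinetic resolution, absolute configuration of 9 under catalyst control, at most half of the racemate usable); closest known reaction type: rhodium-catalysed asymmetric ring opening of oxabenzonorbornadienes by alcohols and its regiodivergent resolution of bridgehead-substituted members, here extended to a non-benzo-fused oxanorbornene carrying endo acetates.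

**Step 6**
Reactants: 9 C6 4-methoxybenzyl ether
Product: 10 [(1R,2R,3R,6S)-2,3-diacetoxy-1,6-dihydroxycyclohex-4-en-1-yl]methyl benzoate (CNP0130780.2)
Conditions: DDQ (1.3 equiv), CH2Cl2/pH 7 phosphate buffer (10:1), 0 °C
Reagents that add atoms: none
Why: Oxidative cleavage of a 4-methoxybenzyl ether: DDQ removes hydride from the electron-rich benzylic position, water captures the oxocarbenium ion and the hemiacetal collapses to 10 and 4-methoxybenzaldehyde, leaving the acetates, the benzoate and the C6–O bond with its configuration untouched, while the buffered wet medium suppresses acyl migration and benzylidene acetal formation onto the C1 hydroxyl.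

**Compound list**

1 | furfuryl alcohol (furan-2-ylmethanol) | OCc1ccco1 | starting material
2 | benzoyl chloride | O=C(Cl)c1ccccc1 | starting material
3 | furfuryl benzoate (furan-2-ylmethyl benzoate) | O=C(OCc1ccco1)c1ccccc1 | intermediate
4 | vinylene carbonate (1,3-dioxol-2-one) | O=C1OC=CO1 | starting material
5 | rac-[(1S,2R,3R,4S)-2,3-(carbonyldioxy)-7-oxabicyclo[2.2.1]hept-5-en-1-yl]methyl benzoate, endo adduct, antipode shown | O=C(OC[C@@]12O[C@@H](C=C1)[C@H]3OC(=O)O[C@@H]23)c1ccccc1 | intermediate
6 | rac-[(1S,2R,3S,4S)-2,3-dihydroxy-7-oxabicyclo[2.2.1]hept-5-en-1-yl]methyl benzoate, endo,cis-diol, antipode shown | O=C(OC[C@@]12O[C@@H](C=C1)[C@@H](O)[C@H]2O)c1ccccc1 | intermediate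
7 | rac-[(1S,2R,3R,4S)-2,3-diacetoxy-7-oxabicyclo[2.2.1]hept-5-en-1-yl]methyl benzoate, endo,cis-diacetate, antipode shown | O=C(OC[C@@]12O[C@@H](C=C1)[C@@H](OC(C)=O)[C@H]2OC(C)=O)c1ccccc1 | intermediate
8 | 4-methoxybenzyl alcohol | COc1ccc(CO)cc1 | starting material
9 | [(1R,2R,3R,6S)-2,3-diacetoxy-1-hydroxy-6-[(4-methoxybenzyl)oxy]cyclohex-4-en-1-yl]methyl benzoate | CC(=O)O[C@@H]1[C@H](OC(C)=O)C=C[C@H](OCc2ccc(OC)cc2)[C@]1(O)COC(=O)c1ccccc1 | intermediate
10 | [(1R,2R,3R,6S)-2,3-diacetoxy-1,6-dihydroxycyclohex-4-en-1-yl]methyl benzoate | CC(=O)O[C@@H]1[C@H](OC(C)=O)C=C[C@H](O)[C@]1(O)COC(=O)c1ccccc1 | target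

**Step count and risks**

Total steps: 6. Longest linear sequence: 6 steps (1 → 3 → 5 → 6 → 7 → 9 → 10).

Steps most likely to fail:

1. Step 5 (the proposed method).
   - What may go wrong: insertion of rhodium into the bridge C–O bond of a non-benzo-fused oxanorbornene may be too slow; attack of the alcohol on the lower face of C6, next to the quaternary C1 and the endo acetate, may stall; or the ligand may fail to send the two antipodes to different bridgehead bonds.
   - Fallback, using classical reactions only: it sets out from 5 and rejoins the route at 9. The antipodes of 5 are first separated by preparative chromatography on a chiral stationary phase (cellulose tris(3,5-dimethylphenylcarbamate)).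
   - BBr3 (CH2Cl2, −78 °C), a standard reagent for cleaving bridging allylic ethers, opens the C4–O bond of the needed antipode to the 6-bromo-1-hydroxy carbonate F1. Bromine is expected on the face away from the carbonate; a C6 epimer or the C4 allylic isomer would serve equally, since all ionise to the same allyl cation.
   - Silver-assisted solvolysis (AgOTf, acetone/H2O, 0 °C) then places oxygen on C6 from the face of C7 by neighbouring-group participation. Either the C7 benzoate carbonyl closes a six-membered dioxanylium ion on the lower face, or the C1 hydroxyl closes an epoxide that water reopens at the allylic C6 with inversion. Both paths lead to the 1,6-trans-diol carbonate F2; a benzoate that ends on O6 is returned to the primary position by acyl migration with Et3N.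
   - The secondary C6 hydroxyl is etherified with 4-methoxybenzyl trichloroacetimidate and catalytic camphorsulfonic acid to the ether carbonate F3. The carbonate is hydrolysed as in step 3 (K2CO3, THF/H2O) to the ether diol F4, and acetylation as in step 4 gives 9.

2. Step 2 (key step).
   - What may go wrong: weak endo/exo facial selectivity, together with slow conversion and cycloreversion at the temperature the unactivated dienophile needs, so that the exo adduct dominates.
   - Fallback: the endo configuration is no longer demanded of the cycloaddition but is set afterwards by reagent approach. It sets out from 3 and 4 and rejoins the route at 6.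
   - The exo cycloadduct F5 that accompanies 5 is hydrolysed (K2CO3, THF/H2O) to the exo,cis-diol F6. Swern oxidation (DMSO, (COCl)2, then Et3N, −78 °C) gives the 2,3-dione F7, which has no enolisable hydrogen.
   - Reduction with NaBH4 (MeOH/CH2Cl2, −78 °C) should deliver hydride on the exo face of both carbonyl groups (the face of the oxygen bridge, away from the C5=C6 alkene) and so give the endo,cis-diol 6.

3. Step 3.
   - What may go wrong: hydrolysis of the benzoate, or its migration from O7 onto the freed C2 oxygen, while the carbonate is being cleaved.
   - Fallback: the chemoselectivity is moved from the hydrolysis to the acylation. It sets out from 5 and rejoins the route at 6.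
   - Carbonate and benzoate are both removed on purpose by methanolysis (K2CO3, MeOH, rt) to the triol F8. The primary C7 hydroxyl alone is then benzoylated with 2 (1.05 equiv) and 2,4,6-collidine in CH2Cl2 at −40 °C to give 6.

Further compounds
F1 | step 5 | [6-bromo-2,3-(carbonyldioxy)-1-hydroxycyclohex-4-en-1-yl]methyl benzoate, bromine cis to the C1 hydroxyl | O=C2O[C@@H]1[C@H](O2)C=C[C@@H](Br)[C@]1(O)COC(=O)c1ccccc1
F2 | step 5 | [2,3-(carbonyldioxy)-1,6-dihydroxycyclohex-4-en-1-yl]methyl benzoate, 1,6-trans-diol | O=C2O[C@@H]1[C@H](O2)C=C[C@H](O)[C@]1(O)COC(=O)c1ccccc1
F3 | step 5 | [2,3-(carbonyldioxy)-1-hydroxy-6-[(4-methoxybenzyl)oxy]cyclohex-4-en-1-yl]methyl benzoate | O=C2O[C@@H]1[C@H](O2)C=C[C@H](OCc3ccc(OC)cc3)[C@]1(O)COC(=O)c1ccccc1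
F4 | step 5 | [1,2,3-trihydroxy-6-[(4-methoxybenzyl)oxy]cyclohex-4-en-1-yl]methyl benzoate | O[C@@H]1[C@H](O)C=C[C@H](OCc2ccc(OC)cc2)[C@]1(O)COC(=O)c1ccccc1
F5 | step 2 | [2,3-(carbonyldioxy)-7-oxabicyclo[2.2.1]hept-5-en-1-yl]methyl benzoate, exo adduct (carbonate syn to the oxygen bridge) | O=C(OC[C@@]12O[C@@H](C=C1)[C@@H]3OC(=O)O[C@H]23)c1ccccc1
F6 | step 2 | [2-exo,3-exo-dihydroxy-7-oxabicyclo[2.2.1]hept-5-en-1-yl]methyl benzoate | O=C(OC[C@@]12O[C@@H](C=C1)[C@H](O)[C@@H]2O)c1ccccc1
F7 | step 2 | (2,3-dioxo-7-oxabicyclo[2.2.1]hept-5-en-1-yl)methyl benzoate | O=C(OC[C@@]12O[C@@H](C=C1)C(=O)C2=O)c1ccccc1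
F8 | step 3 | 1-(hydroxymethyl)-7-oxabicyclo[2.2.1]hept-5-ene-2-endo,3-endo-diol | OC[C@@]12O[C@@H](C=C1)[C@@H](O)[C@H]2O
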